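**Plan**
- Azulene numbering is used for the bicycle: C1 (carbinol with isopropyl), C2=C3, C3a (methyl-bearing ring-fusion carbon), C4, C5, C6 (methyl carbinol), C7, C8 (ester carbon), C8a (ring-fusion CH). The retrosynthesis cuts the vanillate C–O bond, then C1–isopropyl, the C6–O bond (through a 6,7-epoxide), C3a–CH3, and last the ring bonds C4–C5 and C8–C8a together.
- Enabling feature: C4–C3a–C8a of the seven-membered ring maps onto a vinylcarbenoid (carbene carbon plus the ring C=C of a 3-substituted cyclopent-2-enone). C5–C6–C7–C8 maps onto the silyl dienol ether of 3-methylbut-2-enal, which already carries the C8 oxygen and puts its internal alkene at C6=C7.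
- Forward order: the five-membered ring is bought; the seven-membered ring is made by a cyclopropanation/Cope sequence (formal (4+3)); the helper ester carbon is then excised, giving the C3a=C8a enone.
- Then: angular methyl by conjugate addition, 6,7-epoxide, C2=C3 by dehydrogenation, isopropyl addition to C1, epoxide opening to the C6 carbinol, and acylation of the C8 hydroxyl.
- Stereochemistry: C8 from the chiral dirhodium catalyst, relayed by the Cope shift. C3a by addition anti to the C8 silyloxy group; C8a by protonation anti to the angular methyl. C6 by epoxidation anti to the silyloxy group; C1 by addition anti to the C8a–C8 bond.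

Key step: step 3

Assumption: methyl diazoacetate is taken as a purchasable reagent, and the sense of induction of the dirhodium catalyst is taken from its established face model for alkene cyclopropanation; the mirror-image catalyst is the remedy if the sense is opposite.

Step 1
Reactants: 1 3-ethoxycyclopent-2-en-1-one; 2 methyl diazoacetate
Product: 4 methyl 2-diazo-2-(3-oxocyclopent-1-en-1-yl)acetate, via tertiary carbinol adduct 3 (not isolated)
Conditions: LDA (LiN(iPr)2), THF, −78 °C; AcOH; then PPTS, THF/H2O, 23 °C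
Reagents that add atoms: water, O
Why: Lithiated methyl diazoacetate should add 1,2 to the vinylogous ester carbonyl, and mild acid then hydrolyses the enol ether with loss of water (Stork–Danheiser transposition), placing the diazoester carbon on the β-carbon of the new enone without ambiguity of site; no stereocentre is formed.

Step 2
Reactants: 5 3-methylbut-2-enal
Product: 6 triisopropyl{[(1E)-3-methylbuta-1,3-dien-1-yl]oxy}silane
Conditions: TIPSOTf, Et3N, Et2O, 0 → 23 °C
Reagents that add atoms: triisopropylsilyl trifluoromethanesulfonate, CC(C)[Si](OS(=O)(=O)C(F)(F)F)(C(C)C)C(C)C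
Why: O-Silylation of the enal followed by γ-deprotonation (soft enolization) should give the (E) silyl dienol ether, a diene with oxygen on one terminus and the methyl group on C3.

Step 3
Reactants: 4 methyl 2-diazo-2-(3-oxocyclopent-1-en-1-yl)acetate; 6 triisopropyl{[(1E)-3-methylbuta-1,3-dien-1-yl]oxy}silane
Product: 8 methyl (8S,8aR)-6-methyl-1-oxo-8-(triisopropylsilyloxy)-1,2,3,5,8,8a-hexahydroazulene-4-carboxylate, via cis-divinylcyclopropane 7 (not isolated)
Conditions: Rh2(S-DOSP)4 (dirhodium tetrakis[(S)-N-(4-dodecylphenylsulfonyl)prolinate], 1 mol %), hexanes/toluene, slow addition of 4 to 6 (3 equiv), −40 → 23 °C; then 60 °C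
Reagents that add atoms: none
Why: Loss of dinitrogen from 4 gives a rhodium vinylcarbenoid whose carbene carbon adds to the terminal 1,1-disubstituted C=C of 6 (the most nucleophilic and least hindered carbon of the dienol ether), closing a cyclopropane by [2+1] addition with the cyclopentenyl and silyloxyvinyl groups cis (7); this cis-divinylcyclopropane then undergoes a [3,3] sigmatropic (Cope) shift through a boat transition state that breaks the cyclopropane bond between the two substituted carbons and joins the α-carbon of the cyclopentenone to the silyloxy-bearing carbon, so the seven-membered ring is closed by three-to-seven ring expansion (formal (4+3) cycloaddition). The closest known reaction type is the tandem cyclopropanation/Cope rearrangement of vinyldiazoacetates, including ester- and acyl-substituted vinylcarbenoids, with 1-oxygenated dienes. The two cyclopropane stereocentres are set by the chiral dirhodium carboxylate, and the concerted boat Cope shift transfers them into C8 (S) of 8; C8a forms with its hydrogen cis to H-8 because both alkene termini carry only hydrogen in the inward position, and it is erased in step 4. The step needs site selectivity for the distal alkene over the enol-ether alkene, which the trans-1,2-disubstitution of the latter (avoided by such hindered carbenoids) and a hydrocarbon solvent (which disfavours zwitterionic (3+2) pathways) should secure; it also needs the cis-divinyl arrangement, favoured by the usual placement of the carbenoid alkenyl group syn to the π-substituent of the alkene, any trans isomer being brought into the Cope manifold by the final warming. The (S) catalyst is chosen by transposing its face model with styrene to this alkene.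

Step 4
Reactants: 8 methyl (8S,8aR)-6-methyl-1-oxo-8-(triisopropylsilyloxy)-1,2,3,5,8,8a-hexahydroazulene-4-carboxylate
Product: 10 (8S)-6-methyl-8-(triisopropylsilyloxy)-2,3,4,5-tetrahydroazulen-1(8H)-one, via carboxylic acid 9 (not isolated)
Conditions: Me3SnOH, ClCH2CH2Cl, 80 °C; then AcOH, toluene, 100 °C
Reagents that add atoms: none
Why: Trimethyltin hydroxide should cleave the methyl ester under nearly neutral conditions, and the acid, once its C=C has moved into conjugation with the ketone, is a vinylogous β-keto acid that loses CO2 on heating, leaving C4 as CH2 and the C3a=C8a enone with C8 untouched.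

Step 5
Reactants: 10 (8S)-6-methyl-8-(triisopropylsilyloxy)-2,3,4,5-tetrahydroazulen-1(8H)-one
Product: 12 (3aS,8S,8aS)-3a,6-dimethyl-8-(triisopropylsilyloxy)-3,3a,4,5,8,8a-hexahydroazulen-1(2H)-one, via trimethylsilyl enol ether 11 (not isolated)
Conditions: Me2CuLi (from MeLi, CuI), TMSCl, THF, −78 → −40 °C; then 1 M HCl, THF, 0 °C
Reagents that add atoms: lithium dimethylcuprate, [Li+].C[Cu-]C
Why: Chlorotrimethylsilane-accelerated Gilman conjugate addition to the tetrasubstituted enone should form the quaternary C3a with methyl anti to the C8 silyloxy group (held pseudoaxial by allylic strain against the C1 carbonyl), the silyl enol ether guards against β-elimination of the C8 oxygen, and kinetic protonation at C8a anti to the new angular methyl should give the trans ring fusion.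

Step 6
Reactants: 12 (3aS,8S,8aS)-3a,6-dimethyl-8-(triisopropylsilyloxy)-3,3a,4,5,8,8a-hexahydroazulen-1(2H)-one
Product: 13 (3aS,6R,7S,8R,8aS)-6,7-epoxy-3a,6-dimethyl-8-(triisopropylsilyloxy)octahydroazulen-1(2H)-one
Conditions: mCPBA, CH2Cl2, 0 °C
Reagents that add atoms: 3-chloroperoxybenzoic acid, O=C(OO)c1cccc(Cl)c1
Why: Prilezhaev epoxidation of the only electron-rich alkene should occur on the face opposite the allylic triisopropylsilyloxy group, which places the epoxide oxygen, and so the later C6 hydroxyl, trans to the C8 oxygen.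

Step 7
Reactants: 13 (3aS,6R,7S,8R,8aS)-6,7-epoxy-3a,6-dimethyl-8-(triisopropylsilyloxy)octahydroazulen-1(2H)-one
Product: 15 (3aS,6R,7S,8R,8aS)-6,7-epoxy-3a,6-dimethyl-8-(triisopropylsilyloxy)-3a,4,5,6,7,8-hexahydroazulen-1(8aH)-one, via trimethylsilyl enol ether 14 (not isolated)
Conditions: LDA (LiN(iPr)2), TMSCl, THF, −78 °C; then Pd(OAc)2 (1.05 equiv), MeCN, 23 °C
Reagents that add atoms: none
Why: Kinetic deprotonation should take the unhindered C2 methylene and not the tertiary C8a–H, and Saegusa–Ito oxidation of the silyl enol ether by divalent palladium (β-hydride elimination from C3) installs C2=C3 without touching C8a.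

Step 8
Reactants: 15 (3aS,6R,7S,8R,8aS)-6,7-epoxy-3a,6-dimethyl-8-(triisopropylsilyloxy)-3a,4,5,6,7,8-hexahydroazulen-1(8aH)-one
Product: 16 (1S,3aS,6R,7S,8R,8aS)-6,7-epoxy-3a,6-dimethyl-1-(propan-2-yl)-8-(triisopropylsilyloxy)-1,3a,4,5,6,7,8,8a-octahydroazulen-1-ol
Conditions: iPrMgCl, CeCl3, THF, −78 °C
Reagents that add atoms: isopropylmagnesium chloride, CC(C)[Mg]Cl
Why: The organocerium reagent should add 1,2 to the enone without enolization or conjugate addition, on the face of H-8a and anti to both the C8a–C8 bond and the C3a methyl, giving the (1S) tertiary carbinol with isopropyl cis to H-8a.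

Step 9
Reactants: 16 (1S,3aS,6R,7S,8R,8aS)-6,7-epoxy-3a,6-dimethyl-1-(propan-2-yl)-8-(triisopropylsilyloxy)-1,3a,4,5,6,7,8,8a-octahydroazulen-1-ol
Product: 17 (1S,3aS,6R,7S,8R,8aS)-6,7-epoxy-3a,6-dimethyl-1-(propan-2-yl)-1,3a,4,5,6,7,8,8a-octahydroazulene-1,8-diol
Conditions: Bu4NF, THF, 23 °C
Reagents that add atoms: none
Why: Fluoride-mediated desilylation should free the C8 hydroxyl, which guides the hydride in the next step and is acylated later; a Payne shift of this trans epoxy alcohol would lead to the same triol.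

Step 10
Reactants: 17 (1S,3aS,6R,7S,8R,8aS)-6,7-epoxy-3a,6-dimethyl-1-(propan-2-yl)-1,3a,4,5,6,7,8,8a-octahydroazulene-1,8-diol
Product: 18 (1S,3aS,6R,8S,8aS)-3a,6-dimethyl-1-(propan-2-yl)-1,3a,4,5,6,7,8,8a-octahydroazulene-1,6,8-triol
Conditions: LiAlH4, THF, 0 → 40 °C
Reagents that add atoms: none
Why: Hydride opening of the 2,3-epoxy alcohol should occur by SN2 attack at the secondary C7, assisted by delivery from the C8 alkoxyaluminate on the face opposite the epoxide oxygen, so C6 keeps its oxygen with the configuration set in step 6.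

Step 11
Reactants: 18 (1S,3aS,6R,8S,8aS)-3a,6-dimethyl-1-(propan-2-yl)-1,3a,4,5,6,7,8,8a-octahydroazulene-1,6,8-triol; 19 4-acetoxy-3-methoxybenzoic acid
Product: 20 (1S,3aS,6R,8S,8aS)-1,6-dihydroxy-3a,6-dimethyl-1-(propan-2-yl)-1,3a,4,5,6,7,8,8a-octahydroazulen-8-yl 4-acetoxy-3-methoxybenzoate
Conditions: DCC, DMAP (cat.), CH2Cl2, 23 °C
Reagents that add atoms: none
Why: Steglich esterification should acylate the only secondary hydroxyl, the two tertiary hydroxyls being unreactive, with retention at C8.

Step 12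
Reactants: 20 (1S,3aS,6R,8S,8aS)-1,6-dihydroxy-3a,6-dimethyl-1-(propan-2-yl)-1,3a,4,5,6,7,8,8a-octahydroazulen-8-yl 4-acetoxy-3-methoxybenzoate
Product: 21 (1S,3aS,6R,8S,8aS)-1,6-dihydroxy-3a,6-dimethyl-1-(propan-2-yl)-1,3a,4,5,6,7,8,8a-octahydroazulen-8-yl 4-hydroxy-3-methoxybenzoate
Conditions: K2CO3 (cat.), MeOH, 0 °C
Reagents that add atoms: none
Why: Base-catalysed methanolysis should remove the phenolic acetate, which is far more electrophilic than the hindered secondary benzoate, to give the target.

**Compound list**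
1 | 3-ethoxycyclopent-2-en-1-one | CCOC1=CC(=O)CC1 | starting material
2 | methyl diazoacetate | COC(=O)C=[N+]=[N-] | starting material
3 | methyl 2-diazo-2-(3-ethoxy-1-hydroxycyclopent-2-en-1-yl)acetate (racemic) | CCOC1=CC(O)(CC1)C(=[N+]=[N-])C(=O)OC | intermediate
4 | methyl 2-diazo-2-(3-oxocyclopent-1-en-1-yl)acetate | COC(=O)C(=[N+]=[N-])C1=CC(=O)CC1 | intermediate
5 | 3-methylbut-2-enal | CC(C)=CC=O | starting material
6 | triisopropyl{[(1E)-3-methylbuta-1,3-dien-1-yl]oxy}silane | CC(=C)/C=C/O[Si](C(C)C)(C(C)C)C(C)C | intermediate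
7 | methyl (1S,2S)-2-methyl-1-(3-oxocyclopent-1-en-1-yl)-2-[(E)-2-(triisopropylsilyloxy)ethenyl]cyclopropane-1-carboxylate (the two alkenyl groups cis) | COC(=O)[C@]1(C2=CC(=O)CC2)C[C@@]1(C)/C=C/O[Si](C(C)C)(C(C)C)C(C)C | intermediate
8 | methyl (8S,8aR)-6-methyl-1-oxo-8-(triisopropylsilyloxy)-1,2,3,5,8,8a-hexahydroazulene-4-carboxylate | CC(C)[Si](O[C@H]1C=C(C)CC(C(=O)OC)=C2CCC(=O)[C@@H]12)(C(C)C)C(C)C | intermediate
9 | (8S,8aR)-6-methyl-1-oxo-8-(triisopropylsilyloxy)-1,2,3,5,8,8a-hexahydroazulene-4-carboxylic acid | CC(C)[Si](O[C@H]1C=C(C)CC(C(=O)O)=C2CCC(=O)[C@@H]12)(C(C)C)C(C)C | intermediate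
10 | (8S)-6-methyl-8-(triisopropylsilyloxy)-2,3,4,5-tetrahydroazulen-1(8H)-one | CC(C)[Si](O[C@H]1C=C(C)CCC2=C1C(=O)CC2)(C(C)C)C(C)C | intermediate
11 | triisopropyl{[(3aS,8S)-3a,6-dimethyl-1-(trimethylsilyloxy)-2,3,3a,4,5,8-hexahydroazulen-8-yl]oxy}silane | CC(C)[Si](O[C@H]1C=C(C)CC[C@@]2(C)CCC(O[Si](C)(C)C)=C12)(C(C)C)C(C)C | intermediate
12 | (3aS,8S,8aS)-3a,6-dimethyl-8-(triisopropylsilyloxy)-3,3a,4,5,8,8a-hexahydroazulen-1(2H)-one (trans ring fusion, methyl trans to the silyloxy group) | CC(C)[Si](O[C@H]1C=C(C)CC[C@@]2(C)CCC(=O)[C@H]12)(C(C)C)C(C)C | intermediate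
13 | (3aS,6R,7S,8R,8aS)-6,7-epoxy-3a,6-dimethyl-8-(triisopropylsilyloxy)octahydroazulen-1(2H)-one | CC(C)[Si](O[C@H]1[C@@H]2O[C@]2(C)CC[C@@]3(C)CCC(=O)[C@H]13)(C(C)C)C(C)C | intermediate
14 | trimethylsilyl enol ether of 13 (C1–OSiMe3, C1=C2) | CC(C)[Si](O[C@H]1[C@@H]2O[C@]2(C)CC[C@@]3(C)CC=C(O[Si](C)(C)C)[C@H]13)(C(C)C)C(C)C | intermediate
15 | (3aS,6R,7S,8R,8aS)-6,7-epoxy-3a,6-dimethyl-8-(triisopropylsilyloxy)-3a,4,5,6,7,8-hexahydroazulen-1(8aH)-one | CC(C)[Si](O[C@H]1[C@@H]2O[C@]2(C)CC[C@@]3(C)C=CC(=O)[C@H]13)(C(C)C)C(C)C | intermediate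
16 | (1S,3aS,6R,7S,8R,8aS)-6,7-epoxy-3a,6-dimethyl-1-(propan-2-yl)-8-(triisopropylsilyloxy)-1,3a,4,5,6,7,8,8a-octahydroazulen-1-ol | CC(C)[Si](O[C@H]1[C@@H]2O[C@]2(C)CC[C@@]3(C)C=C[C@@](O)(C(C)C)[C@H]13)(C(C)C)C(C)C | intermediate
17 | (1S,3aS,6R,7S,8R,8aS)-6,7-epoxy-3a,6-dimethyl-1-(propan-2-yl)-1,3a,4,5,6,7,8,8a-octahydroazulene-1,8-diol | O[C@H]1[C@@H]2O[C@]2(C)CC[C@@]3(C)C=C[C@@](O)(C(C)C)[C@H]13 | intermediate
18 | (1S,3aS,6R,8S,8aS)-3a,6-dimethyl-1-(propan-2-yl)-1,3a,4,5,6,7,8,8a-octahydroazulene-1,6,8-triol | O[C@H]1C[C@](C)(O)CC[C@@]2(C)C=C[C@@](O)(C(C)C)[C@H]12 | intermediate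
19 | 4-acetoxy-3-methoxybenzoic acid | COc1cc(C(=O)O)ccc1OC(C)=O | starting material
20 | (1S,3aS,6R,8S,8aS)-1,6-dihydroxy-3a,6-dimethyl-1-(propan-2-yl)-1,3a,4,5,6,7,8,8a-octahydroazulen-8-yl 4-acetoxy-3-methoxybenzoate | COc1cc(C(=O)O[C@H]2C[C@](C)(O)CC[C@@]3(C)C=C[C@@](O)(C(C)C)[C@H]23)ccc1OC(C)=O | intermediate
21 | (1S,3aS,6R,8S,8aS)-1,6-dihydroxy-3a,6-dimethyl-1-(propan-2-yl)-1,3a,4,5,6,7,8,8a-octahydroazulen-8-yl 4-hydroxy-3-methoxybenzoate | COc1cc(C(=O)O[C@H]2C[C@](C)(O)CC[C@@]3(C)C=C[C@@](O)(C(C)C)[C@H]23)ccc1O | target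

Total step count: 12. Longest linear sequence: 11 steps (steps 1 and 3 to 12; step 2 is a one-step branch).

**Steps most likely to fail**

Step 3. The acyl-substituted vinylcarbenoid may attack the enol-ether double bond or leak into zwitterionic (3+2) pathways, and the chiral catalyst may transfer little asymmetry to so electron-poor a carbenoid. The fallback masks the ketone so that an ordinary donor/acceptor vinylcarbenoid is used; it sets out from 1 and comes back to the route at 8. Compound 1 and the lithium enolate of methyl acetate (LDA, THF, −78 °C) should give the carbinol adduct methyl 2-(3-ethoxy-1-hydroxycyclopent-2-en-1-yl)acetate F1, which aqueous HCl converts to methyl 2-(3-oxocyclopent-1-en-1-yl)acetate F2. Ketalization with 1,2-bis(trimethylsilyloxy)ethane and catalytic TMSOTf at −78 °C, which leaves the double bond in place, gives methyl 2-(1,4-dioxaspiro[4.4]non-6-en-7-yl)acetate F3. Diazo transfer (p-ABSA, DBU, MeCN), now possible at one carbon only, gives methyl 2-diazo-2-(1,4-dioxaspiro[4.4]non-6-en-7-yl)acetate F4. Reaction with 6 under the conditions of step 3 should give, by way of the ketal cis-divinylcyclopropane F5, the ketal cycloadduct F6, and PPTS in wet acetone then unmasks the ketone to give 8.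

Step 4. The dienolate that forms during ester cleavage or decarboxylation may expel the C8 silyloxy group by β-elimination, or the hindered conjugated ester may resist cleavage. The fallback replaces hydrolysis by acidolysis of a tert-butyl ester; it sets out from 1 and comes back at 9, which is decarboxylated to 10 as in step 4. tert-Butyl diazoacetate is used in step 1 to give, through the carbinol adduct tert-butyl 2-diazo-2-(3-ethoxy-1-hydroxycyclopent-2-en-1-yl)acetate F7, the diazo enone tert-butyl 2-diazo-2-(3-oxocyclopent-1-en-1-yl)acetate F8. The key step with 6 gives, through the cis-divinylcyclopropane tert-butyl ester F9, the cycloadduct tert-butyl (8S,8aR)-6-methyl-1-oxo-8-(triisopropylsilyloxy)-1,2,3,5,8,8a-hexahydroazulene-4-carboxylate F10. TMSOTf and 2,6-lutidine (CH2Cl2, 0 °C) followed by water remove the tert-butyl group as 2-methylpropene without any base strong enough to form the dienolate, giving 9.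

Step 5. The enolate formed in the conjugate addition may expel the C8 silyloxy group, the methyl group may enter with poor facial selectivity, or protonation at C8a may give the cis-fused ketone. The fallback carries the C8 oxygen as a lithium alkoxide, which is not a leaving group and which ties the enolate into a chelate; it sets out from 10 and comes back at 12. Bu4NF removes the silyl group to give (8S)-8-hydroxy-6-methyl-2,3,4,5-tetrahydroazulen-1(8H)-one F11. Deprotonation with MeLi, addition of excess Me2CuLi in Et2O at −78 °C and buffered protonation should give (3aS,8S,8aS)-8-hydroxy-3a,6-dimethyl-3,3a,4,5,8,8a-hexahydroazulen-1(2H)-one F12, whose ring fusion can be equilibrated with mild base, loss of the C8 oxygen being far slower than with the silyl ether. TIPSOTf and 2,6-lutidine then return 12.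

**Further compounds**
F1 | step 3 | methyl 2-(3-ethoxy-1-hydroxycyclopent-2-en-1-yl)acetate | CCOC1=CC(O)(CC(=O)OC)CC1
F2 | step 3 | methyl 2-(3-oxocyclopent-1-en-1-yl)acetate | COC(=O)CC1=CC(=O)CC1
F3 | step 3 | methyl 2-(1,4-dioxaspiro[4.4]non-6-en-7-yl)acetate | COC(=O)CC1=CC2(CC1)OCCO2
F4 | step 3 | methyl 2-diazo-2-(1,4-dioxaspiro[4.4]non-6-en-7-yl)acetate | COC(=O)C(=[N+]=[N-])C1=CC2(CC1)OCCO2
F5 | step 3 | methyl (1S,2S)-1-(1,4-dioxaspiro[4.4]non-6-en-7-yl)-2-methyl-2-[(E)-2-(triisopropylsilyloxy)ethenyl]cyclopropane-1-carboxylate | COC(=O)[C@]1(C2=CC3(CC2)OCCO3)C[C@@]1(C)/C=C/O[Si](C(C)C)(C(C)C)C(C)C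
F6 | step 3 | ethylene ketal (at C1) of methyl (8S,8aR)-6-methyl-1-oxo-8-(triisopropylsilyloxy)-1,2,3,5,8,8a-hexahydroazulene-4-carboxylate | CC(C)[Si](O[C@H]1C=C(C)CC(C(=O)OC)=C2CCC3(OCCO3)[C@@H]12)(C(C)C)C(C)C
F7 | step 4 | tert-butyl 2-diazo-2-(3-ethoxy-1-hydroxycyclopent-2-en-1-yl)acetate | CCOC1=CC(O)(CC1)C(=[N+]=[N-])C(=O)OC(C)(C)C
F8 | step 4 | tert-butyl 2-diazo-2-(3-oxocyclopent-1-en-1-yl)acetate | CC(C)(C)OC(=O)C(=[N+]=[N-])C1=CC(=O)CC1
F9 | step 4 | tert-butyl (1S,2S)-2-methyl-1-(3-oxocyclopent-1-en-1-yl)-2-[(E)-2-(triisopropylsilyloxy)ethenyl]cyclopropane-1-carboxylate | CC(C)(C)OC(=O)[C@]1(C2=CC(=O)CC2)C[C@@]1(C)/C=C/O[Si](C(C)C)(C(C)C)C(C)C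
F10 | step 4 | tert-butyl (8S,8aR)-6-methyl-1-oxo-8-(triisopropylsilyloxy)-1,2,3,5,8,8a-hexahydroazulene-4-carboxylate | CC(C)[Si](O[C@H]1C=C(C)CC(C(=O)OC(C)(C)C)=C2CCC(=O)[C@@H]12)(C(C)C)C(C)C
F11 | step 5 | (8S)-8-hydroxy-6-methyl-2,3,4,5-tetrahydroazulen-1(8H)-one | O[C@H]1C=C(C)CCC2=C1C(=O)CC2
F12 | step 5 | (3aS,8S,8aS)-8-hydroxy-3a,6-dimethyl-3,3a,4,5,8,8a-hexahydroazulen-1(2H)-one | O[C@H]1C=C(C)CC[C@@]2(C)CCC(=O)[C@H]12
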